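**Retrosynthetic overview**
1. Bridge last. The CH2 between C6 of the chromone and C5 of the dihydroisocoumarin is cut to a chromone 6-CH2OH (ortho-quinone methide precursor) and free (3R)-6,8-dihydroxy-3,7-dimethyl-dihydroisocoumarin. C5–H of the latter is its only open arene position and is activated by two hydroxyls.
2. Key disconnection: C3–C4 of the lactone ring. A racemic 1-chloroethyl 2-(chloromethyl)benzoate is closed by an enantioconvergent reductive coupling under nickel/chiral bis(oxazoline) catalysis. That ester is made in the same flask from the aroyl chloride and acetaldehyde, which supplies C3 and its methyl.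
3. Enabling feature: C3 carries the lactone oxygen O2, an acyloxy group that gives a weak C–halogen bond and a planar, stabilised radical, so configuration is erased and reset. C4 is benzylic on the benzene ring, and the aryl ester chain C4–C4a–C8a–C1–O2–C3 holds the two carbons 1,6.
4. The aroyl chloride comes from atraric acid, which already has the fully substituted benzene ring, C1, C4 and the C7 methyl. The ester picks C4 out of the two aryl methyls by lateral lithiation.
5. Ring order: both benzene rings are bought. The pyranone ring (Claisen condensation/cyclodehydration) and the lactone ring (key step) are closed in separate branches, which are then joined.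

Key step: step 6

Assumption: the (S,S)-bis(oxazoline) is taken to deliver the (R)-lactone. Both antipodes of the ligand are available, so the antipode is used if the sense of induction is the opposite.

**Step 1**
Reactants: 1 methyl 2,4-dihydroxy-3,6-dimethylbenzoate (atraric acid)
Product: 2 methyl 2,4-bis(benzyloxy)-3,6-dimethylbenzoate
Conditions: BnBr, K2CO3, DMF, 70 °C
Reagents that add atoms: benzyl bromide, BrCc1ccccc1
Why: Williamson etherification of both phenols, with heating in DMF to overcome the hydrogen bond of the 2-OH to the ester.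

**Step 2**
Reactants: 2 methyl 2,4-bis(benzyloxy)-3,6-dimethylbenzoate
Product: 3 2,4-bis(benzyloxy)-3,6-dimethylbenzoic acid
Conditions: KOH, DMSO/H2O, 100 °C; then HCl, 0 °C
Reagents that add atoms: potassium hydroxide, [K+].[OH-]
Why: Saponification of a doubly ortho-substituted benzoate, forced by poorly solvated hydroxide in DMSO; the benzyl ethers are inert to base.

**Step 3**
Reactants: 3 2,4-bis(benzyloxy)-3,6-dimethylbenzoic acid
Product: 4 tert-butyl 2,4-bis(benzyloxy)-3,6-dimethylbenzoate
Conditions: tert-butyl 2,2,2-trichloroacetimidate, BF3·OEt2 (cat.), CH2Cl2/cyclohexane, rt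
Reagents that add atoms: tert-butyl 2,2,2-trichloroacetimidate, CC(C)(C)OC(=N)C(Cl)(Cl)Cl
Why: Imidate O-tert-butylation alkylates the carboxyl oxygen with a tert-butyl cation equivalent, so the hindered carbonyl carbon is never attacked.

**Step 4**
Reactants: 4 tert-butyl 2,4-bis(benzyloxy)-3,6-dimethylbenzoate
Product: 6 tert-butyl 2,4-bis(benzyloxy)-6-(chloromethyl)-3-methylbenzoate, via benzylic lithium species 5 (not isolated)
Conditions: LiN(iPr)2 (LDA), THF, −78 °C; cannulated into C2Cl6, THF, −78 °C
Reagents that add atoms: hexachloroethane, ClC(Cl)(Cl)C(Cl)(Cl)Cl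
Why: Lateral lithiation of an ortho-toluate removes a proton only from the 6-methyl, whose anion is conjugated to the ester, and electrophilic chlorination by inverse addition keeps the anion away from the product and so suppresses Wurtz-type coupling.

**Step 5**
Reactants: 6 tert-butyl 2,4-bis(benzyloxy)-6-(chloromethyl)-3-methylbenzoate
Product: 7 2,4-bis(benzyloxy)-6-(chloromethyl)-3-methylbenzoyl chloride
Conditions: SOCl2 (neat), rt; evaporated with toluene, used crude
Reagents that add atoms: thionyl chloride, O=S(Cl)Cl
Why: Direct conversion of a tert-butyl ester into the acid chloride by SOCl2 (acid-promoted loss of the tert-butyl group, then chlorination) keeps the medium acidic, so no carboxylate is present to displace the benzylic chloride.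

**Step 6**
Reactants: 7 2,4-bis(benzyloxy)-6-(chloromethyl)-3-methylbenzoyl chloride; 8 acetaldehyde
Product: 10 (3R)-6,8-bis(benzyloxy)-3,7-dimethyl-3,4-dihydro-1H-isochromen-1-one, via racemic 1-chloroethyl ester 9 (not isolated)
Conditions: (a) MeCHO, ZnCl2 (5 mol %), CH2Cl2, −20 → 0 °C, volatiles off; (b) slow addition to NiBr2·diglyme (10 mol %), (S,S)-Bn-BOX [2,2'-(propane-2,2-diyl)bis((4S)-4-benzyl-4,5-dihydrooxazole)] (13 mol %), Mn powder, NaI (0.5 equiv), DMA/THF, 0 °C, high dilution
Reagents that add atoms: none
Why: Proposed new method: ZnCl2 first catalyses the known addition of the acyl chloride across the C=O bond of acetaldehyde, which makes the O2–C3 bond and gives racemic 9; Mn then reduces the nickel salt to zerovalent nickel, this inserts into the benzylic C4–Cl bond, the benzylnickel species (monovalent after one-electron reduction) abstracts the halogen at C3, and the planar α-acyloxy radical is recaptured to a trivalent seven-membered nickelacycle that forms C3–C4 by reductive elimination. The closest known reaction types are the nickel/bis(oxazoline)-catalysed enantioconvergent alkyl–alkyl couplings of racemic 1-haloalkyl esters (also made in the flask from acyl halide and aldehyde) and nickel-catalysed intramolecular cross-electrophile couplings of two alkyl halides; their combination in a lactone-forming ring closure has not been shown. The six-membered lactone ring closes in a formal 6-exo-tet mode, C4 taking the place of the exocyclic halide at C3. The C3 stereocentre is set by the chiral ligand alone: both enantiomers of 9 lose their configuration in the radical, and the ligand sphere decides which radical face is bound and eliminated, so that the racemate should converge on (R)-10. The step needs ring closure to win over benzyl–benzyl dimerisation, hydrodehalogenation and β-hydride loss to the vinyl ester; the 1,6-relation of C3 and C4 across the rigid aryl ester, slow addition at high dilution and low temperature secure the first, and β-hydride loss is reversible because nickel hydride re-adds to the vinyl ester at the same carbon. The two ortho substituents (C4 and the 8-benzyloxy group) twist the ester out of the arene plane, which should ease the rotation to the E-ester geometry that every six-membered lactone needs.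

**Step 7**
Reactants: 10 (3R)-6,8-bis(benzyloxy)-3,7-dimethyl-3,4-dihydro-1H-isochromen-1-one
Product: 11 (3R)-6,8-dihydroxy-3,7-dimethyl-3,4-dihydro-1H-isochromen-1-one
Conditions: H2 (1 atm), 10 % Pd/C, EtOAc/EtOH, rt
Reagents that add atoms: none
Why: Hydrogenolysis cleaves only the two O-benzyl bonds, because the C3–O2 bond is homobenzylic and the stereocentre is therefore untouched.

**Step 8**
Reactants: 12 1-(2,6-dihydroxy-4-methoxyphenyl)ethan-1-one
Product: 14 eugenin (5-hydroxy-7-methoxy-2-methyl-4H-chromen-4-one), via 1,3-diketone 13 (not isolated)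
Conditions: NaH (excess), EtOAc, THF, reflux; then conc. HCl, MeOH, reflux
Reagents that add atoms: ethyl acetate, CCOC(C)=O
Why: Claisen condensation of the ketone enolate with ethyl acetate and acid cyclodehydration close the pyranone ring, and the two equivalent ortho hydroxyls allow only one chromone.

**Step 9**
Reactants: 14 eugenin
Product: 15 5-hydroxy-6-iodo-7-methoxy-2-methyl-4H-chromen-4-one
Conditions: BnMe3N·ICl2, CaCO3, CH2Cl2/MeOH, rt
Reagents that add atoms: benzyltrimethylammonium dichloroiodate, C[N+](C)(C)Cc1ccccc1.Cl[I-]Cl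
Why: Electrophilic aromatic iodination with dichloroiodate is known to go to C6, ortho to the free 5-OH, in 5-hydroxy-7-alkoxy-4H-chromen-4-ones.

**Step 10**
Reactants: 15 5-hydroxy-6-iodo-7-methoxy-2-methyl-4H-chromen-4-one
Product: 16 5-hydroxy-6-(hydroxymethyl)-7-methoxy-2-methyl-4H-chromen-4-one
Conditions: Bu3SnCH2OH, Pd(PPh3)4 (5 mol %), 1,4-dioxane, 100 °C
Reagents that add atoms: (tributylstannyl)methanol, CCCC[Sn](CO)(CCCC)CCCC
Why: Stille hydroxymethylation swaps iodine for CH2OH at the position fixed in step 9, and its neutral medium avoids premature ortho-quinone methide formation.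

**Step 11**
Reactants: 11 (3R)-6,8-dihydroxy-3,7-dimethyl-3,4-dihydro-1H-isochromen-1-one; 16 5-hydroxy-6-(hydroxymethyl)-7-methoxy-2-methyl-4H-chromen-4-one
Product: 17 (3R)-6,8-dihydroxy-5-[(5-hydroxy-7-methoxy-2-methyl-4-oxo-4H-chromen-6-yl)methyl]-3,7-dimethyl-3,4-dihydro-1H-isochromen-1-one (target)
Conditions: TsOH·H2O (10 mol %), (CF3)2CHOH/CH2Cl2, rt → 40 °C, 16 added slowly
Reagents that add atoms: none
Why: Acid ionises the benzylic alcohol, flanked by 5-OH and 7-OMe, to an ortho-quinone methide/benzylic cation that C5 of 11, its only free ring carbon and ortho/para to two hydroxyls, traps in a dehydrative Friedel–Crafts benzylation, while C3 is remote and untouched.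

**Compound list**
1 | methyl 2,4-dihydroxy-3,6-dimethylbenzoate (atraric acid) | COC(=O)c1c(C)cc(O)c(C)c1O | starting material
2 | methyl 2,4-bis(benzyloxy)-3,6-dimethylbenzoate | COC(=O)c1c(C)cc(OCc2ccccc2)c(C)c1OCc1ccccc1 | intermediate
3 | 2,4-bis(benzyloxy)-3,6-dimethylbenzoic acid | OC(=O)c1c(C)cc(OCc2ccccc2)c(C)c1OCc1ccccc1 | intermediate
4 | tert-butyl 2,4-bis(benzyloxy)-3,6-dimethylbenzoate | CC(C)(C)OC(=O)c1c(C)cc(OCc2ccccc2)c(C)c1OCc1ccccc1 | intermediate
5 | tert-butyl 2,4-bis(benzyloxy)-6-(lithiomethyl)-3-methylbenzoate | CC(C)(C)OC(=O)c1c(C[Li])cc(OCc2ccccc2)c(C)c1OCc1ccccc1 | intermediate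
6 | tert-butyl 2,4-bis(benzyloxy)-6-(chloromethyl)-3-methylbenzoate | CC(C)(C)OC(=O)c1c(CCl)cc(OCc2ccccc2)c(C)c1OCc1ccccc1 | intermediate
7 | 2,4-bis(benzyloxy)-6-(chloromethyl)-3-methylbenzoyl chloride | O=C(Cl)c1c(CCl)cc(OCc2ccccc2)c(C)c1OCc1ccccc1 | intermediate
8 | acetaldehyde | CC=O | starting material
9 | rac-1-chloroethyl 2,4-bis(benzyloxy)-6-(chloromethyl)-3-methylbenzoate | CC(Cl)OC(=O)c1c(CCl)cc(OCc2ccccc2)c(C)c1OCc1ccccc1 | intermediate
10 | (3R)-6,8-bis(benzyloxy)-3,7-dimethyl-3,4-dihydro-1H-isochromen-1-one | C[C@@H]1Cc2cc(OCc3ccccc3)c(C)c(OCc3ccccc3)c2C(=O)O1 | intermediate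
11 | (3R)-6,8-dihydroxy-3,7-dimethyl-3,4-dihydro-1H-isochromen-1-one | C[C@@H]1Cc2cc(O)c(C)c(O)c2C(=O)O1 | intermediate
12 | 1-(2,6-dihydroxy-4-methoxyphenyl)ethan-1-one | COc1cc(O)c(C(C)=O)c(O)c1 | starting material
13 | 1-(2,6-dihydroxy-4-methoxyphenyl)butane-1,3-dione | COc1cc(O)c(C(=O)CC(C)=O)c(O)c1 | intermediate
14 | eugenin (5-hydroxy-7-methoxy-2-methyl-4H-chromen-4-one) | COc1cc(O)c2c(=O)cc(C)oc2c1 | intermediate
15 | 5-hydroxy-6-iodo-7-methoxy-2-methyl-4H-chromen-4-one | COc1cc2oc(C)cc(=O)c2c(O)c1I | intermediate
16 | 5-hydroxy-6-(hydroxymethyl)-7-methoxy-2-methyl-4H-chromen-4-one | COc1cc2oc(C)cc(=O)c2c(O)c1CO | intermediate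
17 | (3R)-6,8-dihydroxy-5-[(5-hydroxy-7-methoxy-2-methyl-4-oxo-4H-chromen-6-yl)methyl]-3,7-dimethyl-3,4-dihydro-1H-isochromen-1-one | COc1cc2oc(C)cc(=O)c2c(O)c1Cc1c(O)c(C)c(O)c2c1C[C@@H](C)OC2=O | target

**Step count**
Total steps: 11. Longest linear sequence: 8 (steps 1–7 and 11).

**Steps most likely to fail**

Step 6.
- What may go wrong: intermolecular benzyl–benzyl coupling or plain reduction of either C–Cl bond may outrun ring closure. Facial selectivity at radical capture may also be poor, because the ester carbonyl cannot chelate nickel in the ring-closing geometry.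
- The fallback sets out from 4 and returns at 10, using known chemistry.
- Lithiation of 4 as in step 4 (5) and acylation with N-methoxy-N-methylacetamide should give tert-butyl 2,4-bis(benzyloxy)-3-methyl-6-(2-oxopropyl)benzoate F1.
- TsOH·H2O in warm toluene removes the tert-butyl group and cyclodehydrates the keto acid to 6,8-bis(benzyloxy)-3,7-dimethyl-1H-isochromen-1-one F2.
- Enantioselective hydrogenation of the C3=C4 bond then gives 10. This is a known reaction of 3-substituted isocoumarins under ruthenium–NHC–diamine catalysis ([Ru(cod)(2-methylallyl)2], chiral imidazolinium salt, KOtBu, chiral 1,2-diphenylethane-1,2-diamine, H2). The benzyl ethers should survive this homogeneous catalyst.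

Step 5.
- What may go wrong: after loss of the tert-butyl group, the carboxyl oxygen may attack the chloromethyl carbon (lactonisation to a five-membered ring) before chlorination. The ortho benzyl ether may also be cleaved.
- The fallback sets out from 4 and returns at 9. It builds the ester by carboxylate O-alkylation and unmasks the benzylic chloride last.
- Quenching 5 with PhSeSePh gives tert-butyl 2,4-bis(benzyloxy)-3-methyl-6-[(phenylselanyl)methyl]benzoate F3.
- TFA/CH2Cl2 gives 2,4-bis(benzyloxy)-3-methyl-6-[(phenylselanyl)methyl]benzoic acid F4, which has no leaving group at C4 and cannot lactonise.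
- 1-Chloroethyl chlorosulfate (NaHCO3, Bu4NHSO4, CH2Cl2/H2O) gives rac-1-chloroethyl 2,4-bis(benzyloxy)-3-methyl-6-[(phenylselanyl)methyl]benzoate F5.
- SO2Cl2 (1 equiv, CH2Cl2, −78 → 0 °C) chlorinates selenium, and chloride displaces the tetravalent selenium group at the benzylic carbon. This gives 9, which enters stage (b) of step 6.

Step 11.
- What may go wrong: the chromone cation may self-condense at C8 of a second chromone, the methylene bridge may scramble under acid, or the phenols may be O-alkylated.
- The fallback sets out from 10 and 15 and returns at 17. It fixes both ends of the bridge by cross-coupling.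
- Blanc chloromethylation of 10 ((CH2O)n, HCl in dioxane, ZnCl2) at its only free position gives (3R)-6,8-bis(benzyloxy)-5-(chloromethyl)-3,7-dimethyl-3,4-dihydro-1H-isochromen-1-one F6.
- Zn dust/LiCl in THF gives [(3R)-6,8-bis(benzyloxy)-3,7-dimethyl-1-oxo-3,4-dihydro-1H-isochromen-5-yl]methylzinc chloride F7.
- Negishi coupling with 15 (Pd(OAc)2, SPhos, THF) tolerates the chelated phenol and gives the 6,8-di-O-benzyl ether of the target F8.
- Hydrogenolysis (H2, Pd/C, EtOAc) gives 17.

**Further compounds**
F1 | step 6 | tert-butyl 2,4-bis(benzyloxy)-3-methyl-6-(2-oxopropyl)benzoate | CC(=O)Cc1cc(OCc2ccccc2)c(C)c(OCc2ccccc2)c1C(=O)OC(C)(C)C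
F2 | step 6 | 6,8-bis(benzyloxy)-3,7-dimethyl-1H-isochromen-1-one | CC1=Cc2cc(OCc3ccccc3)c(C)c(OCc3ccccc3)c2C(=O)O1
F3 | step 5 | tert-butyl 2,4-bis(benzyloxy)-3-methyl-6-[(phenylselanyl)methyl]benzoate | CC(C)(C)OC(=O)c1c(C[Se]c2ccccc2)cc(OCc2ccccc2)c(C)c1OCc1ccccc1
F4 | step 5 | 2,4-bis(benzyloxy)-3-methyl-6-[(phenylselanyl)methyl]benzoic acid | OC(=O)c1c(C[Se]c2ccccc2)cc(OCc2ccccc2)c(C)c1OCc1ccccc1
F5 | step 5 | rac-1-chloroethyl 2,4-bis(benzyloxy)-3-methyl-6-[(phenylselanyl)methyl]benzoate | CC(Cl)OC(=O)c1c(C[Se]c2ccccc2)cc(OCc2ccccc2)c(C)c1OCc1ccccc1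
F6 | step 11 | (3R)-6,8-bis(benzyloxy)-5-(chloromethyl)-3,7-dimethyl-3,4-dihydro-1H-isochromen-1-one | C[C@@H]1Cc2c(CCl)c(OCc3ccccc3)c(C)c(OCc3ccccc3)c2C(=O)O1
F7 | step 11 | [(3R)-6,8-bis(benzyloxy)-3,7-dimethyl-1-oxo-3,4-dihydro-1H-isochromen-5-yl]methylzinc chloride | C[C@@H]1Cc2c(C[Zn]Cl)c(OCc3ccccc3)c(C)c(OCc3ccccc3)c2C(=O)O1
F8 | step 11 | (3R)-6,8-bis(benzyloxy)-5-[(5-hydroxy-7-methoxy-2-methyl-4-oxo-4H-chromen-6-yl)methyl]-3,7-dimethyl-3,4-dihydro-1H-isochromen-1-one | COc1cc2oc(C)cc(=O)c2c(O)c1Cc1c(OCc2ccccc2)c(C)c(OCc2ccccc2)c2c1C[C@@H](C)OC2=O
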